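5 questions stand on 4 set-ups with the same charge: which gives the most target, and how much each gives.

the same everywhere: enzyme 11 µM; added ligand 12 µM
- noon: starting material 0.11 M; time 2.5 d; a closed flask charged with all of it at once and left for 2.5 d
- winter: starting material 0.11 M; a single well-mixed tank run continuously and read at steady state, 2.5 d in it on average
- summer: starting material 0.11 M; a single well-mixed tank run continuously and read at steady state, 7.50 d in it on average
- midnight: starting material 0.11 M (fed, over 2.00 d); time 2.5 d; all but starting material at the start; starting material goes in evenly over 2.00 d, the run ends at 2.5 d

    enzyme + added ligand ⇌ idle complex, settled at all times (K1 = 2.7 × 10⁶ L mol⁻¹)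
    target → over-reaction product (k2 = 0.0248 h⁻¹)
    starting material + enzyme → target + enzyme, rate k3*[starting material]*[enzyme]/(1 + ([starting material]/Km3)) (Km3 = 7.54 mM, k3 = 8.14 × 10⁵ L mol⁻¹ h⁻¹)
    starting material + target ⇌ idle adduct, settled at all times (K4 = 55 L mol⁻¹)

- the set-up with the highest amount of target at the outlet or at the end, in percent of the starting material put in ("none" if the first two lie within 2 percentage points) (noon / winter / summer / midnight / none)
- amount of target at the outlet or at the end, in percent of the starting material put in, noon
- amount of target at the outlet or at the end, in percent of the starting material put in, winter
- amount of target at the outlet or at the end, in percent of the starting material put in, summer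
- amount of target at the outlet or at the end, in percent of the starting material put in, midnight

- a species is counted by the starting material in it: one idle adduct counts as two
- amounts and yields of target count idle adduct too
- the stated concentrations are those of everything mixed, before any reaction; amounts are the same in each set-up
- the feed brings no volume worth counting
- in an amount of target, one idle adduct counts as one target
- run time (noon): 2.5 d

Watch one quantity. By my reckoning, the added ligand leaves 1.45 µM of the enzyme free, so the rate law tops out at a ceiling (its Vmax) of 8.88 mM h⁻¹. The clearing time, the charge divided by that ceiling, is 0.516 d.

Hold it against two clocks. In noon it is shorter than the 1.2 d half-life of free target by the over-reaction step, so I treat the charge as converted at the clearing time and decaying for the rest of the run, which gives 30.7%. In midnight the dose takes 2.00 d, longer than the clearing time, so the feed of 2.29 mM h⁻¹ stays under the ceiling and the dose sets the pace. Decaying each portion from its arrival, I get 43.4%. I leave the tanks to the forecast.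

The forecast names midnight, with 30.9% for noon, 40.2% for winter, 18.6% for summer and 50% for midnight, above my figure. Its ground: “the adduct protects it while starting material remains”.

The simulation gives midnight: 30.9% for noon, 40.2% for winter, 18.6% for summer and 49.9% for midnight.

Squeeze the midnight dose into 0.250 d, under the clearing time, and it gives 31.7%, below winter, against the forecast's choice. A noon neighbour with 4.8 × 10⁻⁵ M of added ligand has a clearing time of 6.87 d, beyond its run. Its ceiling allows 36.4% of its charge; at its end it has turned over 33.1%, 46.1% stays free and 20.8% is starting material bound in idle adduct. Midnight is not at rest at its end: 0.11% free starting material remains, but target still stands at 49.9%. At 25.0 d midnight's target is 0% and its over-reaction product >99.9%.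

The numbers of this flask were set for the occasion; the run is a simulation.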